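**Assumption (one line):** the SMILES is taken as written, so the aroyl ring (ring D) is 3,5-dihydroxy-4-prenylphenyl with the carbonyl para to the prenyl group and no ortho-hydroxyl, and the cyclohexene is 3''S,4''R,5''S (C3''/C4'' cis, C4''/C5'' trans); locants: C1'' (C–Me), C2'' (=CH), C3'' (CH bearing ring A through C3'), C4'' (CH–C=O), C5'' (CH–aryl), C6'' (CH2); ring A is the 2',4'-dioxygenated ring of the enone half.

**Retrosynthetic overview**
1. Target 20 ⇒ heptakis-MOM ether 19 (global deprotection last).
2. 19 ⇒ cis-fused aryl δ-lactone 13 + arylboronate 18. Feature used: phenol O-2' of ring A is cis and 1,5 to the C4'' carbonyl carbon, so the target is the ring-opened form of a 6a,10a-cis tetrahydrobenzo[c]chromen-6-one; ring D has no ortho-OH and can therefore enter last as a nucleophile at that carbonyl carbon.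
3. 13 ⇒ dienyl phenol 10 + cinnamic acid 3 by a catalytic enantioselective Diels–Alder/lactonisation. This forms C3''–C4'', C5''–C6'' and the lactone C–O bond and sets C3'', C4'' and C5'' together.
4. 10 ⇒ iodochalcone 7 + dienylboronate 9; 7 ⇒ iodoacetophenone 6 + aldehyde 2; 3 ⇒ 2; 18 ⇒ resorcinol.
5. Ring order: cyclohexene and δ-lactone close together in step 8; the lactone is reopened in step 12.

Key step: step 8

**Step 1**
Reactants: 1 2,4-dihydroxybenzaldehyde
Product: 2 2,4-bis(methoxymethoxy)benzaldehyde
Conditions: MOMCl, i-Pr2NEt, CH2Cl2, 0 → 40 °C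
Reagents that add atoms: chloromethyl methyl ether, COCCl
Why: O-alkylation of both phenols to MOM acetals, the hydrogen-bonded 2-OH needing excess reagent and gentle warming.

**Step 2**
Reactants: 2 2,4-bis(methoxymethoxy)benzaldehyde
Product: 3 (E)-3-[2,4-bis(methoxymethoxy)phenyl]prop-2-enoic acid
Conditions: malonic acid, pyridine, piperidine (cat.), 90 °C
Reagents that add atoms: malonic acid, OC(=O)CC(=O)O
Why: Knoevenagel–Doebner condensation with in situ decarboxylation should give the E-cinnamic acid under basic conditions that leave the MOM acetals intact.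

**Step 3**
Reactants: 4 1-(2,4-dihydroxyphenyl)ethanone
Product: 5 1-(2,4-dihydroxy-3-iodophenyl)ethanone
Conditions: I2, HIO3, EtOH/H2O, rt → 40 °C
Reagents that add atoms: iodine, II; iodic acid, OI(=O)=O
Why: Electrophilic aromatic iodination is expected at C-3, the position ortho to both hydroxyl groups, and the iodic acid re-oxidises iodide so that all iodine is used.

**Step 4**
Reactants: 5 1-(2,4-dihydroxy-3-iodophenyl)ethanone
Product: 6 1-[2-hydroxy-3-iodo-4-(methoxymethoxy)phenyl]ethanone
Conditions: MOMCl (1.1 equiv), K2CO3, acetone, rt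
Reagents that add atoms: chloromethyl methyl ether, COCCl
Why: The 2-OH is held in a hydrogen bond to the acetyl group, so base-mediated O-alkylation with one equivalent of MOMCl should be selective for the 4-OH.

**Step 5**
Reactants: 6 1-[2-hydroxy-3-iodo-4-(methoxymethoxy)phenyl]ethanone; 2 2,4-bis(methoxymethoxy)benzaldehyde
Product: 7 (E)-3-[2,4-bis(methoxymethoxy)phenyl]-1-[2-hydroxy-3-iodo-4-(methoxymethoxy)phenyl]prop-2-en-1-one
Conditions: KOH (aq.), EtOH, rt
Reagents that add atoms: none
Why: Claisen–Schmidt aldol condensation of the methyl ketone with the non-enolisable aldehyde should give the E-enone, the free 2'-OH being tolerated as its phenoxide.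

**Step 6**
Reactants: 8 2-methylbut-1-en-3-yne
Product: 9 (E)-4,4,5,5-tetramethyl-2-(3-methylbuta-1,3-dien-1-yl)-1,3,2-dioxaborolane
Conditions: pinacolborane, Cp2Zr(H)Cl (5 mol %), Et3N (10 mol %), CH2Cl2, rt → 40 °C (sealed)
Reagents that add atoms: pinacolborane, [H]B1OC(C)(C)C(C)(C)O1
Why: Zirconocene-catalysed syn-hydroboration of the terminal alkyne places boron on the terminal carbon and should give the (E)-dienylboronate.

**Step 7**
Reactants: 7 iodochalcone; 9 (E)-dienylboronate
Product: 10 (E)-3-[2,4-bis(methoxymethoxy)phenyl]-1-{2-hydroxy-4-(methoxymethoxy)-3-[(E)-3-methylbuta-1,3-dien-1-yl]phenyl}prop-2-en-1-one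
Conditions: Pd(OAc)2/SPhos (5 mol %), K2CO3, dioxane/H2O, 70 °C
Reagents that add atoms: none
Why: Suzuki–Miyaura coupling of the hindered aryl iodide with the alkenylboronate proceeds with retention of the E geometry, and the acid-sensitive o-hydroxyaryl diene is made only one step before it is used.

**Step 8**
Reactants: 3 (E)-3-[2,4-bis(methoxymethoxy)phenyl]prop-2-enoic acid; 10 dienyl 2'-hydroxychalcone
Product: 13 cis-fused δ-lactone (6aR,7S,10aS)-7-[2,4-bis(methoxymethoxy)phenyl]-4-{(E)-3-[2,4-bis(methoxymethoxy)phenyl]acryloyl}-1-(methoxymethoxy)-9-methyl-6a,7,8,10a-tetrahydro-6H-benzo[c]chromen-6-one, via mixed pivalic anhydride 11 (not isolated), via aryl cinnamate ester 12 (not isolated)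
Conditions: 3, PivCl, i-Pr2NEt, CH2Cl2, 0 °C; then 10, (S)-benzotetramisole (20 mol %), rt → 40 °C
Reagents that add atoms: none
Why: Proposed new method: the mixed anhydride 11 acylates the 2'-OH of 10 to the aryl cinnamate 12, whose o-acylphenoxide leaving group should let the isothiourea re-ionise it to a tight ion pair of an s-cis α,β-unsaturated acyl isothiouronium (O···S locked, LUMO-lowered dienophile) and the dienyl aryloxide (HOMO-raised diene), which undergo [4+2] cycloaddition followed by aryloxide rebound that releases the catalyst. The closest known reaction type is the isothiourea-catalysed Diels–Alder/lactonisation organocascade of α,β-unsaturated acyl ammonium salts with hydroxy-tethered dienes, combined with aryloxide-turnover catalysis of α,β-unsaturated aryl esters; new here are the phenol as the tethered nucleophile and the non-silyloxy aryl diene. The cyclohexene closes by a normal-demand [4+2] (bonds C3''–C4'' and C5''–C6'', with the larger diene HOMO coefficient at the CH2 terminus matching the dienophile β-carbon), and the δ-lactone closes by 6-exo-trig acyl substitution of the aryloxide on the acyl ammonium carbon. C4'' and C5'' are set by the catalyst, whose pseudo-axial phenyl group shields one face of the acyl ammonium so that the diene adds to the other (the s-cis model predicts 4''R,5''S for the (S)-catalyst, and the (R)-catalyst is the mirror-image option), their trans relation comes from the E-cinnamoyl geometry, and C3'' is set cis to the acyl carbon by the endo-carbonyl mode, the only one that keeps the aryloxide within reach of the acyl carbon and can lactonise to the cis-fused ring. The step needs enantiofacial and endo selectivity, and the racemic thermal intramolecular cycloaddition of 12 is suppressed by working at or below 40 °C.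

**Step 9**
Reactants: 14 resorcinol
Product: 15 1,3-bis(methoxymethoxy)benzene
Conditions: MOMCl, i-Pr2NEt, CH2Cl2, 0 °C → rt
Reagents that add atoms: chloromethyl methyl ether, COCCl
Why: Standard O-alkylation of both phenols installs the two directing groups needed for the next step.

**Step 10**
Reactants: 15 1,3-bis(methoxymethoxy)benzene
Product: 17 1,3-bis(methoxymethoxy)-2-(3-methylbut-2-en-1-yl)benzene, via 2-lithio-1,3-bis(methoxymethoxy)benzene 16 (not isolated)
Conditions: n-BuLi, THF, 0 °C; then CuI (10 mol %), prenyl bromide, −78 °C → rt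
Reagents that add atoms: 1-bromo-3-methylbut-2-ene, CC(C)=CCBr
Why: Directed ortho-metalation between the two cooperating MOM ethers, followed by copper-assisted SN2 allylation, should place the prenyl group at C-2.

**Step 11**
Reactants: 17 1,3-bis(methoxymethoxy)-2-(3-methylbut-2-en-1-yl)benzene
Product: 18 2-[3,5-bis(methoxymethoxy)-4-(3-methylbut-2-en-1-yl)phenyl]-4,4,5,5-tetramethyl-1,3,2-dioxaborolane
Conditions: B2pin2, [Ir(OMe)(cod)]2 (1.5 mol %), dtbpy (3 mol %), THF, 60 °C
Reagents that add atoms: bis(pinacolato)diboron, CC1(C)OB(OC1(C)C)B1OC(C)(C)C(C)(C)O1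
Why: Sterically controlled iridium-catalysed C–H borylation should take the only C–H without an ortho substituent (C-5), and the trisubstituted prenyl alkene is expected to be slow to hydroborate.

**Step 12**
Reactants: 13 cis-fused δ-lactone; 18 arylboronate
Product: 19 2'-hydroxy heptakis(methoxymethyl) ether of 20 (3''S,4''R,5''S; all phenols except O-2' of ring A as MOM ethers)
Conditions: [Pd(IPr)(cinnamyl)Cl] (5 mol %), K3PO4, H2O (3 equiv), THF, 60 °C
Reagents that add atoms: none
Why: Pd–NHC-catalysed acyl C–O Suzuki–Miyaura coupling of an aryl ester (here a cyclic one, activated by the o-acyl group on the phenoxide leaving group) should give the aryl ketone and release the 2'-phenol by oxidative addition, transmetalation and reductive elimination, without passing through an enolate at C4''.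

**Step 13**
Reactants: 19 heptakis-MOM ether
Product: 20 target, CC(C)=CCc1c(O)cc(C(=O)[C@H]2[C@@H](c3c(O)ccc(C(=O)/C=C/c4ccc(O)cc4O)c3O)C=C(C)C[C@@H]2c2ccc(O)cc2O)cc1O
Conditions: HCl (about 1 M in MeOH/THF 4:1), rt → 35 °C; NaHCO3 quench
Reagents that add atoms: none
Why: Acid-catalysed acetal exchange of the seven MOM ethers with methanol, run under the mildest conditions that work, is chosen to limit cyclisation of the prenyl group onto its flanking phenols.

**Compound list**
1 | 2,4-dihydroxybenzaldehyde | O=Cc1ccc(O)cc1O | starting material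
2 | 2,4-bis(methoxymethoxy)benzaldehyde | O=Cc1ccc(OCOC)cc1OCOC | intermediate
3 | (E)-3-[2,4-bis(methoxymethoxy)phenyl]prop-2-enoic acid | OC(=O)/C=C/c1ccc(OCOC)cc1OCOC | intermediate
4 | 1-(2,4-dihydroxyphenyl)ethanone | CC(=O)c1ccc(O)cc1O | starting material
5 | 1-(2,4-dihydroxy-3-iodophenyl)ethanone | CC(=O)c1ccc(O)c(I)c1O | intermediate
6 | 1-[2-hydroxy-3-iodo-4-(methoxymethoxy)phenyl]ethanone | CC(=O)c1ccc(OCOC)c(I)c1O | intermediate
7 | (E)-3-[2,4-bis(methoxymethoxy)phenyl]-1-[2-hydroxy-3-iodo-4-(methoxymethoxy)phenyl]prop-2-en-1-one | O=C(/C=C/c1ccc(OCOC)cc1OCOC)c1ccc(OCOC)c(I)c1O | intermediate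
8 | 2-methylbut-1-en-3-yne | CC(=C)C#C | starting material
9 | (E)-4,4,5,5-tetramethyl-2-(3-methylbuta-1,3-dien-1-yl)-1,3,2-dioxaborolane | CC(=C)/C=C/B1OC(C)(C)C(C)(C)O1 | intermediate
10 | (E)-3-[2,4-bis(methoxymethoxy)phenyl]-1-{2-hydroxy-4-(methoxymethoxy)-3-[(E)-3-methylbuta-1,3-dien-1-yl]phenyl}prop-2-en-1-one | CC(=C)/C=C/c1c(O)c(C(=O)/C=C/c2ccc(OCOC)cc2OCOC)ccc1OCOC | intermediate
11 | (E)-3-[2,4-bis(methoxymethoxy)phenyl]prop-2-enoic pivalic anhydride | CC(C)(C)C(=O)OC(=O)/C=C/c1ccc(OCOC)cc1OCOC | intermediate
12 | 2'-O-[(E)-2,4-bis(methoxymethoxy)cinnamoyl] ester of 10 | CC(=C)/C=C/c1c(OC(=O)/C=C/c2ccc(OCOC)cc2OCOC)c(C(=O)/C=C/c2ccc(OCOC)cc2OCOC)ccc1OCOC | intermediate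
13 | (6aR,7S,10aS)-7-[2,4-bis(methoxymethoxy)phenyl]-4-{(E)-3-[2,4-bis(methoxymethoxy)phenyl]acryloyl}-1-(methoxymethoxy)-9-methyl-6a,7,8,10a-tetrahydro-6H-benzo[c]chromen-6-one | O=C1Oc2c(C(=O)/C=C/c3ccc(OCOC)cc3OCOC)ccc(OCOC)c2[C@H]2C=C(C)C[C@H](c3ccc(OCOC)cc3OCOC)[C@@H]12 | intermediate
14 | resorcinol | Oc1cccc(O)c1 | starting material
15 | 1,3-bis(methoxymethoxy)benzene | COCOc1cccc(OCOC)c1 | intermediate
16 | 2-lithio-1,3-bis(methoxymethoxy)benzene | [Li]c1c(OCOC)cccc1OCOC | intermediate
17 | 1,3-bis(methoxymethoxy)-2-(3-methylbut-2-en-1-yl)benzene | CC(C)=CCc1c(OCOC)cccc1OCOC | intermediate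
18 | 2-[3,5-bis(methoxymethoxy)-4-(3-methylbut-2-en-1-yl)phenyl]-4,4,5,5-tetramethyl-1,3,2-dioxaborolane | CC(C)=CCc1c(OCOC)cc(cc1OCOC)B1OC(C)(C)C(C)(C)O1 | intermediate
19 | 2'-hydroxy heptakis(methoxymethyl) ether of 20 (3''S,4''R,5''S) | CC(C)=CCc1c(OCOC)cc(C(=O)[C@H]2[C@@H](c3c(OCOC)ccc(C(=O)/C=C/c4ccc(OCOC)cc4OCOC)c3O)C=C(C)C[C@@H]2c2ccc(OCOC)cc2OCOC)cc1OCOC | intermediate
20 | target (kuwanon J as specified by the SMILES) | CC(C)=CCc1c(O)cc(C(=O)[C@H]2[C@@H](c3c(O)ccc(C(=O)/C=C/c4ccc(O)cc4O)c3O)C=C(C)C[C@@H]2c2ccc(O)cc2O)cc1O | target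

**Step count and risk**
Total steps: 13. Longest linear sequence: 7 (steps 3, 4, 5, 7, 8, 12, 13).

Steps most likely to fail:

1. **Step 8 (Proposed new method).** The aryl ester 12 may not re-ionise to the acyl isothiouronium, so that no catalysed cycloaddition takes place, or the cycloaddition may run with poor enantiofacial or endo selectivity. Fallback (known chemistry, covalent tether in place of the ion pair): setting out from 3 and 10, the mixed anhydride 11 is used with DMAP in place of the chiral catalyst so that the aryl cinnamate 12 is isolated. Heating 12 in degassed xylene (about 140 °C, BHT, high dilution) should effect the thermal ester-tethered intramolecular Diels–Alder reaction; the short planar four-atom tether should allow only the cis-fused lactone, and the E-cinnamate fixes the trans C4''/C5'' relation. The product is the racemate, that is 13 together with the ent-lactone F1, and preparative chiral SFC brings the sequence back to the route at 13.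

2. **Step 12.** Hydrolysis of the activated lactone by the aqueous base may outrun oxidative addition at the hindered α-branched acyl carbon, the acyl–palladium species may decarbonylate, or the liberated 2'-phenoxide may close onto the enone to a flavanone. Fallback (classical acyl substitution under redox protection of the enone): setting out from 13, aminolysis with MeNHOMe·HCl/Me2AlCl opens the lactone to the Weinreb amide F2. Luche reduction (NaBH4, CeCl3, MeOH, −40 °C) masks the chalcone carbonyl as the allylic alcohol F3 (mixture of carbinol epimers). Boronate 18 is converted with CuBr2 (MeOH/H2O) into the aryl bromide F4, and bromine–lithium exchange (t-BuLi, −78 °C) gives the aryllithium F5. After deprotonation of the phenol and the alcohol of F3 with MeLi, F5 adds once to the Weinreb amide to give the keto alcohol F6. MnO2 then re-oxidises the doubly activated allylic alcohol selectively and brings the sequence back to the route at 19.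

3. **Step 13.** Under protic acid the prenyl group may cyclise onto a flanking phenol to a chroman, the 2'-hydroxychalcone may close to a flavanone, or the ring A phenol may form a cyclic ketal with the C4'' ketone. Fallback (aprotic silyl-transfer cleavage in place of Brønsted acid solvolysis): setting out from 19, TMSOTf/2,2'-bipyridyl in MeCN at 0 °C converts the aryl MOM ethers into aryl trimethylsilyl ethers, giving the per-O-trimethylsilyl ether F7. The silyl ethers are then hydrolysed with water/KHCO3 at room temperature, which brings the sequence back to the route at the target 20.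

**Further compounds**
F1 | step 8 | ent-13, (6aS,7R,10aR)-lactone | O=C1Oc2c(C(=O)/C=C/c3ccc(OCOC)cc3OCOC)ccc(OCOC)c2[C@@H]2C=C(C)C[C@@H](c3ccc(OCOC)cc3OCOC)[C@H]12
F2 | step 12 | Weinreb amide from ring-opening of 13 (2'-OH free) | CON(C)C(=O)[C@H]1[C@@H](c2c(OCOC)ccc(C(=O)/C=C/c3ccc(OCOC)cc3OCOC)c2O)C=C(C)C[C@@H]1c1ccc(OCOC)cc1OCOC
F3 | step 12 | allylic alcohol from 1,2-reduction of the enone of F2 (carbinol epimers) | CON(C)C(=O)[C@H]1[C@@H](c2c(OCOC)ccc(C(O)/C=C/c3ccc(OCOC)cc3OCOC)c2O)C=C(C)C[C@@H]1c1ccc(OCOC)cc1OCOC
F4 | step 12 | 5-bromo-1,3-bis(methoxymethoxy)-2-(3-methylbut-2-en-1-yl)benzene | CC(C)=CCc1c(OCOC)cc(Br)cc1OCOC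
F5 | step 12 | [3,5-bis(methoxymethoxy)-4-(3-methylbut-2-en-1-yl)phenyl]lithium | [Li]c1cc(OCOC)c(CC=C(C)C)c(OCOC)c1
F6 | step 12 | keto alcohol, 19 with the enone carbonyl reduced to CH(OH) (carbinol epimers) | CC(C)=CCc1c(OCOC)cc(C(=O)[C@H]2[C@@H](c3c(OCOC)ccc(C(O)/C=C/c4ccc(OCOC)cc4OCOC)c3O)C=C(C)C[C@@H]2c2ccc(OCOC)cc2OCOC)cc1OCOC
F7 | step 13 | octakis(trimethylsilyl) ether of 20 | CC(C)=CCc1c(O[Si](C)(C)C)cc(C(=O)[C@H]2[C@@H](c3c(O[Si](C)(C)C)ccc(C(=O)/C=C/c4ccc(O[Si](C)(C)C)cc4O[Si](C)(C)C)c3O[Si](C)(C)C)C=C(C)C[C@@H]2c2ccc(O[Si](C)(C)C)cc2O[Si](C)(C)C)cc1O[Si](C)(C)C
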